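The arene is assembled from acyclic pieces. Its benzene ring is para-disubstituted and nothing more: C1 bears the hydroxyl, C4 the CH2CH2O–acyl arm, C2/C3/C5/C6 are CH. Such a ring is the dehydrogenation product of a 4-substituted cyclohex-2-enone (C1 = C=O), which is disconnected at C4–C5 and C2=C3 into methyl vinyl ketone (C1, C2, C5, C6) and the formyl and α-carbons (C3, C4) of 4-oxobutyl heptatriacontanoate, an aldehyde that already carries the whole C37 ester. A single enamine Michael–aldol operation forges both bonds and the carbocycle, placing the side chain unavoidably para to oxygen.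

Key step: step 5

Remark on the chemistry: hexatriacontanoic acid is assumed purchasable from lipid suppliers, and since the C36/C37 compounds are waxes that dissolve only in warm solvents, each step is specified at a temperature that keeps the chain in solution.

Step 1
Reactants: 1 hexatriacontanoic acid
Product: 2 hexatriacontanoyl chloride
Conditions: (COCl)2 (1.5 equiv), DMF (cat.), PhMe, 45 °C; evaporate
Reagents that add atoms: oxalyl chloride, ClC(=O)C(=O)Cl
Why: Catalytic DMF turns oxalyl chloride into the Vilsmeier chloroiminium species, which activates the acid and delivers the acyl chloride (acid chloride formation) with only gaseous by-products, warm toluene keeping the C36 chain dissolved.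

Step 2
Reactants: 2 hexatriacontanoyl chloride
Product: 3 1-diazoheptatriacontan-2-one
Conditions: TMSCHN2 (2.0 equiv, 2 M in hexanes), THF/MeCN (3:1), 0 → 25 °C; evaporate
Reagents that add atoms: trimethylsilyldiazomethane, C[Si](C)(C)C=[N+]=[N-]
Why: The nucleophilic diazo carbon is acylated by the acid chloride and chloride removes the silyl group, giving the α-diazoketone (first stage of the Arndt–Eistert homologation) without the need to handle diazomethane.

Step 3
Reactants: 3 1-diazoheptatriacontan-2-one; 4 butane-1,4-diol
Product: 6 4-hydroxybutyl heptatriacontanoate, via ketene 5 (not isolated)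
Conditions: PhCO2Ag (10 mol%), Et3N (3 equiv), butane-1,4-diol (10 equiv), THF, 55 °C, dark
Reagents that add atoms: none
Why: Silver-promoted Wolff rearrangement expels dinitrogen with 1,2-shift of the C35 alkyl group to give the ketene, which acylates one hydroxyl of the diol present in tenfold excess, so the mono-ester should dominate (Arndt–Eistert homologation with in situ esterification).

Step 4
Reactants: 6 4-hydroxybutyl heptatriacontanoate
Product: 7 4-oxobutyl heptatriacontanoate
Conditions: IBX (1.5 equiv), EtOAc, 75 °C; filter warm
Reagents that add atoms: none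
Why: IBX oxidation of a primary alcohol should stop cleanly at the aldehyde, tolerates the ester, and runs as a suspension in hot ethyl acetate in which the waxy substrate dissolves and the spent oxidant is filtered off.

Step 5
Reactants: 7 4-oxobutyl heptatriacontanoate; 8 methyl vinyl ketone
Product: 11 2-(4-oxocyclohex-2-en-1-yl)ethyl heptatriacontanoate (racemic), via enamine 9 (not isolated), via keto-aldehyde 10 (not isolated)
Conditions: pyrrolidine (1.1 equiv), 4 Å MS, PhMe, 40 °C; 8 (1.5 equiv, slow addition), 40 °C; then AcOH, NaOAc, H2O, 90 °C
Reagents that add atoms: none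
Why: Pyrrolidine condenses with the aldehyde of 7 to give enamine 9, whose nucleophilic β-carbon (the former aldehyde α-carbon, carrying the CH2CH2O–acyl arm) adds to the CH2 terminus of 8 and so forms C4–C5, and the aqueous acetate buffer then hydrolyses the adduct to keto-aldehyde 10. In the same buffer the methyl ketone enolises towards its CH3 group, this carbon attacks the aldehyde carbonyl, and E1cB loss of water installs C2=C3 in conjugation with the ketone. The closest known reaction type is the Stork enamine Robinson annulation of α-monosubstituted aldehydes with methyl vinyl ketone to 4-alkylcyclohex-2-enones. The ring closes in the 6-(enolendo)-exo-trig mode, the only alternatives being strained four-membered aldols, so the side chain can only end up at C4, para to the carbonyl carbon. The C4 stereocentre arises in the Michael step with no controlling element and is therefore racemic, which is immaterial because it becomes an sp2 arene carbon in step 6. The selectivities needed are C- over N-alkylation with a single Michael addition, secured by the monosubstituted enamine and slow addition of 8, and survival of the fatty ester, secured by the near-neutral amine/acetate medium.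

Step 6
Reactants: 11 2-(4-oxocyclohex-2-en-1-yl)ethyl heptatriacontanoate (racemic)
Product: 12 2-(4-hydroxyphenyl)ethyl heptatriacontanoate
Conditions: Pd(O2CCF3)2 (5 mol%), 2-(dimethylamino)pyridine (10 mol%), TsOH·H2O (20 mol%), O2 (1 atm), DMSO/PhCl (1:1), 80 °C
Reagents that add atoms: none
Why: In this aerobic dehydrogenation catalysed by divalent palladium the enol of 11 is palladated at C6, β-hydride elimination from C5 gives the cyclohexa-2,5-dienone, and this tautomerises through its C4–H to the phenol while O2 returns zerovalent palladium to the divalent state, erasing the racemic centre and leaving ester and alkyl chain untouched.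

Compound list
1 | hexatriacontanoic acid | CCCCCCCCCCCCCCCCCCCCCCCCCCCCCCCCCCCC(=O)O | starting material
2 | hexatriacontanoyl chloride | CCCCCCCCCCCCCCCCCCCCCCCCCCCCCCCCCCCC(=O)Cl | intermediate
3 | 1-diazoheptatriacontan-2-one | CCCCCCCCCCCCCCCCCCCCCCCCCCCCCCCCCCCC(=O)C=[N+]=[N-] | intermediate
4 | butane-1,4-diol | OCCCCO | starting material
5 | heptatriacont-1-en-1-one (pentatriacontylketene) | CCCCCCCCCCCCCCCCCCCCCCCCCCCCCCCCCCCC=C=O | intermediate
6 | 4-hydroxybutyl heptatriacontanoate | CCCCCCCCCCCCCCCCCCCCCCCCCCCCCCCCCCCCC(=O)OCCCCO | intermediate
7 | 4-oxobutyl heptatriacontanoate | CCCCCCCCCCCCCCCCCCCCCCCCCCCCCCCCCCCCC(=O)OCCCC=O | intermediate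
8 | methyl vinyl ketone (but-3-en-2-one) | CC(=O)C=C | starting material
9 | (E)-4-(pyrrolidin-1-yl)but-3-en-1-yl heptatriacontanoate | CCCCCCCCCCCCCCCCCCCCCCCCCCCCCCCCCCCCC(=O)OCC/C=C/N1CCCC1 | intermediate
10 | 3-formyl-6-oxoheptyl heptatriacontanoate (racemic) | CCCCCCCCCCCCCCCCCCCCCCCCCCCCCCCCCCCCC(=O)OCCC(C=O)CCC(C)=O | intermediate
11 | 2-(4-oxocyclohex-2-en-1-yl)ethyl heptatriacontanoate (racemic) | CCCCCCCCCCCCCCCCCCCCCCCCCCCCCCCCCCCCC(=O)OCCC1C=CC(=O)CC1 | intermediate
12 | 2-(4-hydroxyphenyl)ethyl heptatriacontanoate | CCCCCCCCCCCCCCCCCCCCCCCCCCCCCCCCCCCCC(=O)OCCc1ccc(O)cc1 | target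

Total step count: 6. Longest linear sequence: 6 steps (1 → 2 → 3 → 6 → 7 → 11 → 12).

Steps most likely to fail

Step 5. The enamine or the free aldehyde may self-condense, the enone acceptor may polymerise or add twice, or ring closure may stall because the waxy substrate aggregates in the buffered two-phase medium. The fallback sets out from 7, returns at 10 and rejoins the route at 11. Aldehyde 7 is converted with TMSCl, NaI and Et3N in MeCN/PhMe into the silyl enol ether (Z)-4-(trimethylsilyloxy)but-3-en-1-yl heptatriacontanoate F1. A Mukaiyama–Michael addition of F1 to 8, promoted by BF3·OEt2 in CH2Cl2/MeNO2 at −20 °C with aqueous work-up, should give keto-aldehyde 10, this time isolated. Acid-catalysed cyclodehydration (TsOH cat., PhMe, reflux, Dean–Stark) then closes 10 to 11. The same two bonds are made, but through a Lewis-acid manifold that avoids free amine and basic enolisation.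

Step 6. The dehydrogenation may stall through deposition of metallic palladium or poor solvation of the lipid-like substrate in DMSO, leaving partial conversion. The fallback sets out from 11 and returns at 12. Soft enolisation with TMSOTf/Et3N (CH2Cl2/PhMe, 0 → 25 °C) should give the cross-conjugated silyl dienol ether 2-[4-(trimethylsilyloxy)cyclohexa-2,4-dien-1-yl]ethyl heptatriacontanoate F2. Oxidation of F2 with DDQ (1.1 equiv, PhMe, 25 °C) followed by dilute HCl work-up removes two hydrogens and the silyl group, the resulting dienone tautomerising to phenol 12.

Step 3. The ketene may acylate both hydroxyls of the diol, or the rearrangement may remain incomplete if the diazoketone or the silver salt leaves solution. The fallback sets out from 3 and returns at 7, bypassing 6 and step 4. The Wolff rearrangement is run in the presence of pent-4-en-1-ol (1.5 equiv; PhCO2Ag, Et3N, THF, 55 °C), which can give only one ester, pent-4-en-1-yl heptatriacontanoate F3. Lemieux–Johnson cleavage of the terminal alkene of F3 (K2OsO4·2H2O cat., NaIO4, 2,6-lutidine, dioxane/H2O, 40 °C) should deliver aldehyde 7 directly.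

Further compounds
F1 | step 5 | (Z)-4-(trimethylsilyloxy)but-3-en-1-yl heptatriacontanoate | CCCCCCCCCCCCCCCCCCCCCCCCCCCCCCCCCCCCC(=O)OCC/C=C\O[Si](C)(C)C
F2 | step 6 | 2-[4-(trimethylsilyloxy)cyclohexa-2,4-dien-1-yl]ethyl heptatriacontanoate (racemic) | CCCCCCCCCCCCCCCCCCCCCCCCCCCCCCCCCCCCC(=O)OCCC1C=CC(O[Si](C)(C)C)=CC1
F3 | step 3 | pent-4-en-1-yl heptatriacontanoate | CCCCCCCCCCCCCCCCCCCCCCCCCCCCCCCCCCCCC(=O)OCCCC=C
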